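How much faster does target form, at the moment asked about, when more free catalyst goes into the flask?

all flasks: gas 62 mM (held); free catalyst 0.18 mM

| run | starting material | second substrate | remark |
|---|---|---|---|
| alder | 0.18 M | 0.72 M | run made earlier |
| flask | 0.36 M | 0.720 M |  |

alder run (percent of the starting material charged)

| time / h | target / % | starting material / % |
|---|---|---|
| 0.667 | 0 | 98.9 |
| 1.33 | 1.3 | 99.7 |
| 2.00 | 1.3 | 97.8 |
| 3.00 | 3.0 | 93.9 |
| 4.00 | 6.9 | 94.4 |
| 5.00 | 8.1 | 92.0 |

(standard deviation of a reading: 1 percentage point)

- factor on the rate of making target when 30% of the starting material are converted if free catalyst is charged twice over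
- factor on the rate when 30% of the starting material are converted if free catalyst is charged at 2.0 mM instead

- in percentages every species weighs as the starting material in it: one homo dimer counts as two
- at the start none of reagent is dissolved
- the numbers in the tables scatter by 1 percentage point (one standard deviation)
- what may be going on: starting material + free catalyst <-> catalyst intermediate A; reagent + catalyst intermediate A -> free catalyst + target; second substrate + free catalyst <-> catalyst intermediate B; reagent + catalyst intermediate B -> free catalyst + second product; gas <-> reagent; 2 starting material -> homo dimer
- no earlier run changes the charge of free catalyst; that part of a forecast is a guess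

We count turnovers. Reaching 30% in the flask takes 600 turnovers per catalyst. From 3.00 h to 5.00 h the alder readings give the turnover rate, target made per hour per catalyst charged, as 25.5 h⁻¹. That line, followed back, reaches zero at a lag of 1.82 h.

Take the main step first, with reagent plentiful: the rate follows the catalyst, and the factors are 2 and 11.1. Now add the gas step. We assume that reagent dissolves in proportion to the gap below [gas], so in our reckoning more catalyst draws [reagent] down. Let f be [reagent]/[gas] on the straight stretch. Taking the lag as the time reagent needs to get there, and balancing uptake against turnover, we get f(1 − f) = turnover rate × [free catalyst] × lag / [gas]. So f is 0.161 or 0.839. One run can't separate these, and we bet on the lower. Catalyst multiplied by c then gives the factor c/(f + c(1 − f)), which is 1.09 and 1.17. Last, add the rest: second substrate spends reagent unseen, which in the same balance raises f, so we commit to slightly more than these two numbers.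

The forecast gives 1.3 (from 1.05 to 1.8) and 1.7 (from 1.1 to 4.5), higher than ours, from “comparable constants”.

The flask gives 1.13 and 1.26, above our two numbers.

    starting material + free catalyst ⇌ catalyst intermediate A (K = 4.85 M⁻¹, k = 5270 M⁻¹ h⁻¹)
    reagent + catalyst intermediate A → free catalyst + target (k = 4750 M⁻¹ h⁻¹)
    second substrate + free catalyst ⇌ catalyst intermediate B (K = 0.450 M⁻¹, k = 20900 M⁻¹ h⁻¹)
    reagent + catalyst intermediate B → free catalyst + second product (k = 5480 M⁻¹ h⁻¹)
    gas ⇌ reagent, rate k5*(csat - [reagent]) (kL = 0.140 h⁻¹)
    2 starting material → homo dimer (k = 2.01 × 10⁻⁴ M⁻¹ h⁻¹)

At the alder turnover rate, the 600 turnovers take 23.5 h, and the flask reached 30% at 21.0 h. Gas uptake ran throughout, with [reagent] at 0.0100 M after 2.50 h and 0.0132 M after 25.0 h, while catalyst intermediate A, the resting state, held 51.0% of the catalyst after 12.5 h. By 25.0 h the flask held 35.5% target, and its second product stood at 0.0347 M.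

The readings stem from a simulated flask from invented constants; scatter was added.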